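**Retrosynthetic overview**
1. Lupalbigenin 14 comes from the 6,3'-diallyl isoflavone 13 by double olefin cross-metathesis with 2-methyl-2-butene.
2. Both C-allyl groups come from one double aromatic Claisen rearrangement of the 5,4'-di-O-allyl-7-O-benzyl isoflavone 11; C6 is the only open ortho position of the 5-O-allyl ether.
3. Ring C is formed last: chalcone 6 undergoes oxidative 1,2-aryl migration to acetal 7, which is closed with acid to the isoflavone.
4. The key C–C bond is made by an intermolecular Claisen–Schmidt aldol condensation of acetophenone 2 (ring A) with aldehyde 4 (ring B).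
5. 2 comes from phloroacetophenone 1 and 4 from 4-hydroxybenzaldehyde 3; rings A and B are bought as arenes.

Assumption: lupalbigenin has no stereocentre and no stereogenic double bond, so the "single enantiomer" is simply the one achiral compound drawn.

**Route**

Step 1
Reactants: 1 1-(2,4,6-trihydroxyphenyl)ethan-1-one (phloroacetophenone)
Product: 2 1-[2,4-bis(benzyloxy)-6-hydroxyphenyl]ethan-1-one
Conditions: BnBr (2.1 equiv), K2CO3 (2.5 equiv), DMF, rt to 60 °C
Reagents that add atoms: benzyl bromide, BrCc1ccccc1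
Why: Williamson ether synthesis in which the 4-OH and one 2-OH are benzylated while the last ortho-OH, held in a hydrogen bond to the acetyl carbonyl, stays free.

Step 2
Reactants: 3 4-hydroxybenzaldehyde
Product: 4 4-(methoxymethoxy)benzaldehyde
Conditions: MOMCl (1.3 equiv), i-Pr2NEt (1.5 equiv), CH2Cl2, 0 °C to rt
Reagents that add atoms: chloromethyl methyl ether, COCCl
Why: O-alkylation of the phenol with the reactive α-chloro ether gives a MOM acetal that is stable to base and removable with dilute acid.

Step 3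
Reactants: 2 1-[2,4-bis(benzyloxy)-6-hydroxyphenyl]ethan-1-one; 4 4-(methoxymethoxy)benzaldehyde
Product: 6 (E)-1-[2,4-bis(benzyloxy)-6-hydroxyphenyl]-3-[4-(methoxymethoxy)phenyl]prop-2-en-1-one, via aldol adduct 5 (not isolated)
Conditions: KOH (50% aq.), EtOH, rt, 36 h; then cold dilute HCl to pH 5
Reagents that add atoms: none
Why: Claisen–Schmidt crossed aldol condensation in which the methyl ketone enolate of 2 adds to the non-enolisable aldehyde 4 and E1cB dehydration gives the conjugated enone with the thermodynamic E geometry, all protecting groups being base-stable.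

Step 4
Reactants: 6 (E)-1-[2,4-bis(benzyloxy)-6-hydroxyphenyl]-3-[4-(methoxymethoxy)phenyl]prop-2-en-1-one
Product: 7 1-[2,4-bis(benzyloxy)-6-hydroxyphenyl]-3,3-dimethoxy-2-[4-(methoxymethoxy)phenyl]propan-1-one
Conditions: Tl(NO3)3·3H2O (1.2 equiv), MeOH–HC(OMe)3 (3:1), rt, 3 h; filter off TlNO3, NaHCO3 work-up
Reagents that add atoms: methanol, CO
Why: Oxidative 1,2-aryl migration of a 2'-hydroxychalcone by trivalent thallium, in which methanol adds at the β-carbon, the electron-rich 4-alkoxyphenyl group shifts to the α-carbon as monovalent thallium leaves, and the oxocarbenium ion is trapped as the dimethyl acetal (the new stereocentre is racemic and is destroyed in step 5).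

Step 5
Reactants: 7 1-[2,4-bis(benzyloxy)-6-hydroxyphenyl]-3,3-dimethoxy-2-[4-(methoxymethoxy)phenyl]propan-1-one
Product: 9 5,7-bis(benzyloxy)-3-(4-hydroxyphenyl)-4H-chromen-4-one, via MOM-protected isoflavone 8 (not isolated)
Conditions: 10% HCl, MeOH–THF, reflux, 3 h
Reagents that add atoms: none
Why: Acid-catalysed cyclocondensation (the free phenol attacks the acetal-derived oxocarbenium ion and methanol is eliminated to close ring C) followed by acidic methanolysis of the MOM acetal, conditions under which benzyl ethers survive.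

Step 6
Reactants: 9 5,7-bis(benzyloxy)-3-(4-hydroxyphenyl)-4H-chromen-4-one
Product: 10 7-(benzyloxy)-5-hydroxy-3-(4-hydroxyphenyl)-4H-chromen-4-one
Conditions: MgBr2·OEt2 (3 equiv), toluene–Et2O, 80 °C; dilute HCl work-up
Reagents that add atoms: none
Why: Chelation-controlled Lewis-acid ether cleavage in which magnesium is bound between the C4 carbonyl and the peri 5-oxygen, so bromide removes only that benzyl group and the unchelated 7-O-benzyl ether remains.

Step 7
Reactants: 10 7-(benzyloxy)-5-hydroxy-3-(4-hydroxyphenyl)-4H-chromen-4-one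
Product: 11 7-(benzyloxy)-5-(prop-2-en-1-yloxy)-3-[4-(prop-2-en-1-yloxy)phenyl]-4H-chromen-4-one
Conditions: allyl bromide (5 equiv), K2CO3 (5 equiv), DMF, 60 °C, 16 h
Reagents that add atoms: allyl bromide, C=CCBr
Why: Double Williamson O-allylation in which the 4'-OH reacts readily and the hydrogen-bonded 5-OH is driven to completion by excess halide and warming, the 7-oxygen being blocked as its benzyl ether.

Step 8
Reactants: 11 7-(benzyloxy)-5-(prop-2-en-1-yloxy)-3-[4-(prop-2-en-1-yloxy)phenyl]-4H-chromen-4-one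
Product: 12 7-(benzyloxy)-5-hydroxy-3-[4-hydroxy-3-(prop-2-en-1-yl)phenyl]-6-(prop-2-en-1-yl)-4H-chromen-4-one
Conditions: PhNEt2, 205 °C, Ar, sealed tube, 6 h
Reagents that add atoms: none
Why: Double aromatic Claisen rearrangement ([3,3]-sigmatropic) in which the 5-O-allyl group can only move to C6 (its other ortho position is the ring-fusion carbon C4a) and the 4'-O-allyl group moves to the equivalent 3'/5' positions, tautomerisation restoring both phenols.

Step 9
Reactants: 12 7-(benzyloxy)-5-hydroxy-3-[4-hydroxy-3-(prop-2-en-1-yl)phenyl]-6-(prop-2-en-1-yl)-4H-chromen-4-one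
Product: 13 5,7-dihydroxy-3-[4-hydroxy-3-(prop-2-en-1-yl)phenyl]-6-(prop-2-en-1-yl)-4H-chromen-4-one
Conditions: BCl3 (4 equiv), pentamethylbenzene (3 equiv), CH2Cl2, −78 °C, 45 min; MeOH then H2O quench
Reagents that add atoms: none
Why: Lewis-acid debenzylation with a cation scavenger, in which BCl3 ionises the aryl benzyl ether at low temperature and pentamethylbenzene captures the benzyl cation by Friedel–Crafts alkylation, so the terminal alkenes and the electron-rich ring A are untouched.

Step 10
Reactants: 13 5,7-dihydroxy-3-[4-hydroxy-3-(prop-2-en-1-yl)phenyl]-6-(prop-2-en-1-yl)-4H-chromen-4-one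
Product: 14 lupalbigenin
Conditions: 2-methyl-2-butene (large excess), second-generation Grubbs catalyst (H2IMes)(PCy3)Cl2Ru=CHPh (2 × 5 mol %), CH2Cl2, 40 °C, sealed tube, 16 h
Reagents that add atoms: 2-methyl-2-butene, CC=C(C)C
Why: Olefin cross-metathesis in which the ruthenium alkylidene exchanges the terminal CH2 of each allyl group for an isopropylidene unit from the excess trisubstituted alkene with loss of propene, a reaction that tolerates free phenols and the chromone.

**Compound list**
1 | 1-(2,4,6-trihydroxyphenyl)ethan-1-one (phloroacetophenone) | CC(=O)c1c(O)cc(O)cc1O | starting material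
2 | 1-[2,4-bis(benzyloxy)-6-hydroxyphenyl]ethan-1-one | CC(=O)c1c(O)cc(OCc2ccccc2)cc1OCc1ccccc1 | intermediate
3 | 4-hydroxybenzaldehyde | O=Cc1ccc(O)cc1 | starting material
4 | 4-(methoxymethoxy)benzaldehyde | COCOc1ccc(C=O)cc1 | intermediate
5 | 1-[2,4-bis(benzyloxy)-6-hydroxyphenyl]-3-hydroxy-3-[4-(methoxymethoxy)phenyl]propan-1-one (racemic aldol adduct, not isolated) | COCOc1ccc(C(O)CC(=O)c2c(O)cc(OCc3ccccc3)cc2OCc2ccccc2)cc1 | intermediate
6 | (E)-1-[2,4-bis(benzyloxy)-6-hydroxyphenyl]-3-[4-(methoxymethoxy)phenyl]prop-2-en-1-one | COCOc1ccc(/C=C/C(=O)c2c(O)cc(OCc3ccccc3)cc2OCc2ccccc2)cc1 | intermediate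
7 | 1-[2,4-bis(benzyloxy)-6-hydroxyphenyl]-3,3-dimethoxy-2-[4-(methoxymethoxy)phenyl]propan-1-one (racemic) | COCOc1ccc(C(C(OC)OC)C(=O)c2c(O)cc(OCc3ccccc3)cc2OCc2ccccc2)cc1 | intermediate
8 | 5,7-bis(benzyloxy)-3-[4-(methoxymethoxy)phenyl]-4H-chromen-4-one (not isolated) | COCOc1ccc(-c2coc3cc(OCc4ccccc4)cc(OCc4ccccc4)c3c2=O)cc1 | intermediate
9 | 5,7-bis(benzyloxy)-3-(4-hydroxyphenyl)-4H-chromen-4-one | O=c1c(-c2ccc(O)cc2)coc2cc(OCc3ccccc3)cc(OCc3ccccc3)c12 | intermediate
10 | 7-(benzyloxy)-5-hydroxy-3-(4-hydroxyphenyl)-4H-chromen-4-one | O=c1c(-c2ccc(O)cc2)coc2cc(OCc3ccccc3)cc(O)c12 | intermediate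
11 | 7-(benzyloxy)-5-(prop-2-en-1-yloxy)-3-[4-(prop-2-en-1-yloxy)phenyl]-4H-chromen-4-one | C=CCOc1ccc(-c2coc3cc(OCc4ccccc4)cc(OCC=C)c3c2=O)cc1 | intermediate
12 | 7-(benzyloxy)-5-hydroxy-3-[4-hydroxy-3-(prop-2-en-1-yl)phenyl]-6-(prop-2-en-1-yl)-4H-chromen-4-one | C=CCc1cc(-c2coc3cc(OCc4ccccc4)c(CC=C)c(O)c3c2=O)ccc1O | intermediate
13 | 5,7-dihydroxy-3-[4-hydroxy-3-(prop-2-en-1-yl)phenyl]-6-(prop-2-en-1-yl)-4H-chromen-4-one | C=CCc1cc(-c2coc3cc(O)c(CC=C)c(O)c3c2=O)ccc1O | intermediate
14 | lupalbigenin, 5,7-dihydroxy-3-[4-hydroxy-3-(3-methylbut-2-en-1-yl)phenyl]-6-(3-methylbut-2-en-1-yl)-4H-chromen-4-one (achiral) | CC(C)=CCc1cc(-c2coc3cc(O)c(CC=C(C)C)c(O)c3c2=O)ccc1O | target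

**Step count**
Total steps: 10. Longest linear sequence: 9 steps (1 → 2 → 6 → 7 → 9 → 10 → 11 → 12 → 13 → 14, that is steps 1 and 3 to 10).

**Steps most likely to fail, with fallbacks**

Step 4 (oxidative aryl migration). Risks are aurone formation, partial loss of the MOM group in the nitric acid that is generated, and over-oxidation of ring A. The fallback sets out from chalcone 6 and returns at 8. Chalcone 6 is first isomerised by intramolecular oxa-Michael addition (NaOAc, EtOH, reflux) to racemic 5,7-bis(benzyloxy)-2-[4-(methoxymethoxy)phenyl]chroman-4-one F1. This flavanone then undergoes the hypervalent-iodine 2,3-aryl migration with dehydrogenation (PhI(OAc)2, HC(OMe)3, catalytic H2SO4, rt), which gives isoflavone 8. Compound 8 is isolated this time and taken through the HCl/MeOH treatment of step 5 to 9.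

Step 6 (selective 5-O-debenzylation). The risk is incomplete discrimination between the 5- and 7-benzyl ethers. The fallback sets out from 9 and returns at 10. Both benzyl groups are removed by hydrogenolysis (H2, Pd/C, EtOAc–MeOH, rt) to give genistein, 5,7-dihydroxy-3-(4-hydroxyphenyl)-4H-chromen-4-one F2. The 7-OH is the most acidic hydroxyl (a vinylogous acid para to the pyrone carbonyl), so it alone is re-benzylated with one equivalent of benzyl bromide and KHCO3 in DMF at rt, giving 10.

Step 8 (double Claisen rearrangement). Risks are para-migration to C8, incomplete rearrangement of one ether, and thermal decomposition. The fallback sets out from 10, bypasses 11 and returns at 12. Compound 10 is iodinated ortho to each free hydroxyl with benzyltrimethylammonium dichloroiodate (2.1 equiv, CaCO3, CH2Cl2–MeOH, rt) to give 7-(benzyloxy)-5-hydroxy-3-(4-hydroxy-3-iodophenyl)-6-iodo-4H-chromen-4-one F3. The C6 selectivity relies on the known preference of this reagent for the position next to the chelated 5-OH and is the uncertain point of this fallback. A double Stille coupling with allyltributylstannane (Pd(PPh3)4, LiCl, DMF, 90 °C) then gives 12.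

**Further compounds**
F1 | step 4 | 5,7-bis(benzyloxy)-2-[4-(methoxymethoxy)phenyl]chroman-4-one (racemic) | COCOc1ccc(C2CC(=O)c3c(OCc4ccccc4)cc(OCc4ccccc4)cc3O2)cc1
F2 | step 6 | 5,7-dihydroxy-3-(4-hydroxyphenyl)-4H-chromen-4-one (genistein) | O=c1c(-c2ccc(O)cc2)coc2cc(O)cc(O)c12
F3 | step 8 | 7-(benzyloxy)-5-hydroxy-3-(4-hydroxy-3-iodophenyl)-6-iodo-4H-chromen-4-one | O=c1c(-c2ccc(O)c(I)c2)coc2cc(OCc3ccccc3)c(I)c(O)c12
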